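Remark: the target is achiral (no stereocentre, no double-bond geometry), so nothing stereochemical has to be set. Methyl undec-10-enoate, bromobenzene, 9-BBN, 4-hydroxy-6-methyl-2H-pyran-2-one and Mg(OMe)2 in methanol are taken as catalogue chemicals.

Compound numbers used throughout: 1 methyl undec-10-enoate, 2 bromobenzene, 3 B-alkylborane (in flask), 4 methyl 11-phenylundecanoate, 5 triacetic acid lactone, 6 its dilithio dianion (in flask), 7 the 6-(2-oxoalkyl)pyrone, 8 the open-chain triketo ester (in flask), 9 the target.

## The problem

The target 9 is an acylphloroglucinol: ring A is a benzene ring with hydroxyl groups on C2, C4 and C6 and, on C1, a ketone carbonyl C1' that continues as ten methylene groups (C2' to C11') to an unsubstituted phenyl ring B. The chain and ring B are inert and the molecule has no stereocentre, so all the difficulty lies in ring A. A finished ring A is a 1,3,5-triol with three nucleophilic oxygens and three equivalent nucleophilic carbons that must end up with exactly one acyl group, on carbon; a plan that buys the ring must control C- against O-acylation and mono- against polyacylation by stoichiometry alone, or carry three ether protecting groups and remove them next to a ketone. The free triol is also oxidised easily as its anion, so ring A should appear late and be released by acidification. The enabling feature is the oxygen pattern: along the seven-carbon path C1'(=O), C1, C2(OH), C3, C4(OH), C5, C6(OH) every second carbon carries oxygen, and C6 is bonded back to C1. This is the folded form of a linear 3,5,7-trioxoalkanoate (a tetraketide), whose ester carbon becomes ring C6, whose C6 methylene becomes ring C1 and whose C7 ketone becomes C1'. One Claisen condensation forming the ring bond C1-C6 therefore creates ring A with all four oxygenated carbons and the single acyl group in place, and because the three C-OH positions are equivalent the closure has no regiochemical ambiguity once it runs in the Claisen sense. The open poly-beta-carbonyl chain is prone to aldol closure and retro-Claisen cleavage, so it must stay masked until it is folded.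

## Retrosynthesis

Disconnection 1 (9 to 8 to 7). The ring bond C1-C6 of ring A is cut in the Claisen sense. This gives methyl 3,5,7-trioxo-17-phenylheptadecanoate 8, whose C6 methylene is to acylate its own ester carbon C1. Compound 8 is not a practical intermediate, so it is masked as its enol lactone, 4-hydroxy-6-(2-oxo-12-phenyldodecyl)-2H-pyran-2-one 7, an isomer of 9. Compared with the neighbouring cut of the aryl-carbonyl bond C1-C1', this cut needs no ready-made triphenol, cannot over-acylate and uses no protecting groups. Pyrone 7 has no benzenoid ring A and no free polyphenol, and it is one step from a commercial pyrone. The forward reaction must open the lactone with methoxide and close ring A by Claisen condensation (C6 to C1), not by aldol condensation (C2 to C7). Magnesium methoxide in methanol is chosen for this.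

Disconnection 2 (7 to 4 + 5). The bond between the side-chain methylene on pyrone C6 and the side-chain ketone carbon is cut. This leads to triacetic acid lactone 5, which is the triketide already in lactone form, and methyl 11-phenylundecanoate 4, which supplies the fourth ketide carbonyl with the whole chain. The alternative of building the tetraketide linearly from acetoacetate-type dianions would pass through free, unstable polyketo esters and need more steps. The forward reaction is acylation of the dianion of 5 at its 6-methyl carbon by a simple ester.

Disconnection 3 (4 to 1 + 2). The bond between benzylic C11' and ring B is cut, giving methyl undec-10-enoate 1 and bromobenzene 2. Hydroboration of the terminal alkene gives borane 3, which is coupled with 2 in a B-alkyl Suzuki-Miyaura reaction. The cut is chosen because 1 is a commodity C11 ester that already contains the chain and the ester in the right oxidation state, so the acyl donor 4 is made in one operation.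

## Roads not taken

Alternative 1: the most obvious cut is the aryl-carbonyl bond C1-C1', made by Friedel-Crafts acylation of benzene-1,3,5-triol A2 with 11-phenylundecanoyl chloride A1 and AlCl3, or by the Fries or Houben-Hoesch variants.
- Ring A is bought, and selectivity rests on stoichiometry only: A2 offers three oxygens and three equivalent carbons to the acylium ion derived from A1.
- The monoacylated ring still carries three donor groups, so O-acylation and a second C-acylation by A1 compete.
- A stoichiometric Lewis acid is needed, and the polar product must be separated from excess A2.
- From ester 4 it takes three operations (hydrolysis, chloride formation, acylation), against two in the chosen plan, where the single acyl group is a consequence of how ring A is built.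

Alternative 2: the same bond C1-C1' is cut with reversed polarity. 1,3,5-Trimethoxybenzene A4 is lithiated to 2,4,6-trimethoxyphenyllithium A5, which adds to N-methoxy-N-methyl-11-phenylundecanamide A3 to give 11-phenyl-1-(2,4,6-trimethoxyphenyl)undecan-1-one A6. Threefold O-demethylation of A6 with BBr3 follows.
- Monoacylation of A5 by A3 is clean, but the three methyl ethers of A4 are carried only to be removed.
- The two ethers of A6 ortho to the ketone cleave readily through chelation; the para ether needs forcing conditions on an electron-rich aryl ketone.
- The sequence from 4 is amide formation to A3, addition of A5 and deprotection, longer than the chosen plan, which uses no protecting group.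

Alternative 3: an electrochemical cut inside the chain, between C6' and C7'. A mixed Kolbe electrolysis of 7-oxo-7-(2,4,6-trimethoxyphenyl)heptanoic acid A7 and 6-phenylhexanoic acid A8 would give the same ketone A6, to be demethylated as before.
- The radical coupling is statistical, so homo-coupling of A7 and of A8 competes with the cross-coupling.
- The trimethoxyaryl ketone of A7 is likely to be oxidised at the anode near the potential that decarboxylation needs.
- A7 still requires an aryl-acyl bond and three methyl ethers, so the real problem of ring A is untouched.
- The bond made from A7 and A8 is an unfunctionalised CH2-CH2 bond that the commodity ester 1 already contains.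

Key step: step 3

## Route

Step 1
Reactants: 1 methyl undec-10-enoate; 2 bromobenzene
Product: 4 methyl 11-phenylundecanoate, via B-alkylborane 3 (not isolated)
Conditions: 9-BBN (1.1 equiv), THF, 0 °C to rt; then 2, PdCl2(dppf) (3 mol %), K3PO4 (3 M aq), THF/DMF, 60 °C
Reagents that add atoms: none
Why: Anti-Markovnikov hydroboration of the terminal alkene with 9-BBN, then B-alkyl Suzuki-Miyaura coupling of borane 3 with bromobenzene; the methyl ester tolerates 9-BBN at room temperature and the phosphate base, and 9-BBN leaves only a hydrogen atom in 4.

Step 2
Reactants: 5 4-hydroxy-6-methyl-2H-pyran-2-one (triacetic acid lactone); 4 methyl 11-phenylundecanoate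
Product: 7 pyrone 4-hydroxy-6-(2-oxo-12-phenyldodecyl)-2H-pyran-2-one, via dilithio dianion 6 (not isolated)
Conditions: 5 (2 equiv), LiN(iPr)2 (LDA, 4 equiv), THF, -78 to -20 °C; then 4 (1 equiv), -78 °C to rt; 1 M HCl
Reagents that add atoms: none
Why: Claisen-type acylation of the dianion of triacetic acid lactone at its more basic 6-methylene carbanion (ahead of O4 or C3) by the ester; the second equivalent of dianion deprotonates the new, more acidic keto-methylene of the product and so protects the ketone from further addition, and lithium stays only in 6.

Step 3
Reactants: 7 pyrone 4-hydroxy-6-(2-oxo-12-phenyldodecyl)-2H-pyran-2-one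
Product: 9 acylphloroglucinol 11-phenyl-1-(2,4,6-trihydroxyphenyl)undecan-1-one, via triketo ester 8 (not isolated)
Conditions: Mg(OMe)2 (8 equiv), MeOH, reflux, Ar; then 1 M HCl, 0 °C
Reagents that add atoms: none
Why: Biomimetic pyrone-to-arene ring transformation: methoxide adds to the lactone carbonyl of 7 and expels the enolate oxygen on pyrone C6, giving the magnesium chelate of triketo ester 8, the unmasked tetraketide. In 8 the most acidic hydrogens are those on C4 and C6, each between two ketones, so the magnesium-bound enolate sits on the 3,5,7-trione and leaves the C2 methylene and the C1 ester un-ionised, the ester being the one carbonyl not tied up in a chelate. C-Acylation of the magnesium diketonate carbon C6 by ester carbon C1 is an intramolecular Claisen (Dieckmann-type) condensation, whose closest known reaction type is the Mg(OMe)2 conversion of simple 6-(2-oxoalkyl)-4-hydroxy-2-pyrones into acylphloroglucinols; it closes ring A in the favoured 6-(enolexo)-exo-trig mode. Loss of methoxide gives a 2-acylcyclohexane-1,3,5-trione that tautomerises at once to the aromatic trihydroxyphenyl ketone, held as a magnesium chelate between the ketone and an ortho phenoxide, which makes the closure irreversible. The selectivity needed is Claisen closure (C6 to C1) over aldol closure (C2 to C7, leading to a resorcylate); it is secured by the absence of water, so the ester is not saponified to an unreactive carboxylate, by chelation of C7 in the diketonate, which lowers its electrophilicity, and by the reversibility of the aldol addition. The methoxy group of 8 comes from the reagent and leaves again as methanol, so 9 is an isomer of 7 and no reagent atom remains in it. No stereocentre is formed, and ring B and the decamethylene chain are spectators.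

## Compound list

1 | methyl undec-10-enoate | C=CCCCCCCCCC(=O)OC | starting material
2 | bromobenzene | Brc1ccccc1 | starting material
3 | methyl 11-(9-borabicyclo[3.3.1]nonan-9-yl)undecanoate | COC(=O)CCCCCCCCCCB1C2CCCC1CCC2 | intermediate
4 | methyl 11-phenylundecanoate | COC(=O)CCCCCCCCCCc1ccccc1 | intermediate
5 | 4-hydroxy-6-methyl-2H-pyran-2-one (triacetic acid lactone) | CC1=CC(O)=CC(=O)O1 | starting material
6 | dilithium salt of the O4,6-methylene dianion of 5 | [Li+].[Li+].[CH2-]C1=CC([O-])=CC(=O)O1 | intermediate
7 | 4-hydroxy-6-(2-oxo-12-phenyldodecyl)-2H-pyran-2-one | O=C(CCCCCCCCCCc1ccccc1)CC1=CC(O)=CC(=O)O1 | intermediate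
8 | methyl 3,5,7-trioxo-17-phenylheptadecanoate (present as its magnesium enolate chelate) | COC(=O)CC(=O)CC(=O)CC(=O)CCCCCCCCCCc1ccccc1 | intermediate
9 | 11-phenyl-1-(2,4,6-trihydroxyphenyl)undecan-1-one | O=C(CCCCCCCCCCc1ccccc1)c1c(O)cc(O)cc1O | target

## Step count and risk

Total step count: 3. Longest linear sequence: 3 steps (1 to 4 to 7 to 9).

Least certain steps:

Step 3 (key step). Three things can go wrong:
- The open chain may close in the aldol sense (C2 onto the C7 ketone) in competition with the Claisen closure. The C7 ketone here is an alkyl ketone and more electrophilic than an aryl ketone.
- Lactone opening may be slow, because the 4-oxidopyrone is a poor electrophile, and methoxide may then cleave the chain of 8 by retro-Claisen reaction.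
- The phloroglucinolate may be oxidised if air enters.

Fallback: give up the ring construction and attach the chain to a ready-made ring A. The fallback sets out from 4. Saponification (LiOH, THF/H2O) should give 11-phenylundecanoic acid F1. Oxalyl chloride with catalytic DMF in CH2Cl2 should convert F1 into 11-phenylundecanoyl chloride F2. Friedel-Crafts acylation of excess commercial benzene-1,3,5-triol with F2 (AlCl3, CH2Cl2/MeNO2, 0 °C to rt) should then give 9 directly, where the fallback rejoins the route.

Step 2. Two things can go wrong:
- Proton transfer from the alpha-methylene of ester 4 to the basic dianion 6 (enolisation in place of acylation) would return 4 or lead to its self-condensation.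
- The low solubility of the dilithio salt in THF may slow the acylation and allow O-acylation.

Fallback: mask the tetraketide as a dioxinone and assemble it on a soluble dianion. The fallback sets out from 4. Treatment with MeNHOMe·HCl and iPrMgCl (THF, -20 °C) should give N-methoxy-N-methyl-11-phenylundecanamide F3. The known 2,2-dimethyl-6-(2-oxopropyl)-4H-1,3-dioxin-4-one F4 is made in one step from commercial 2,2,6-trimethyl-4H-1,3-dioxin-4-one with LiN(SiMe3)2 and acetyl chloride. The dianion of F4 (LiN(iPr)2, 2 equiv, THF, -78 °C) should be acylated at the terminal methyl carbon by F3 to give 6-(2,4-dioxo-14-phenyltetradecyl)-2,2-dimethyl-4H-1,3-dioxin-4-one F5. Heating F5 in toluene at 110 °C should expel acetone to give the acylketene 17-phenylheptadec-1-ene-1,3,5,7-tetrone F6. The ketene carbon of F6 is trapped by the enol oxygen on C5 to close the 4-hydroxy-2-pyrone ring, giving 7, where the fallback rejoins the route.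

Step 1. Beta-hydride elimination or protodeboronation at the alkyl-palladium or alkylborane stage would give reduced or isomerised chain ends in place of the coupled product. The aqueous base may also hydrolyse part of the ester on prolonged heating.

Fallback: join ring B by olefin metathesis. The fallback sets out from 1. Cross-metathesis with excess styrene (second-generation Grubbs catalyst, CH2Cl2, 40 °C) should give methyl (E)-11-phenylundec-10-enoate F7. Hydrogenation of F7 (H2, Pd/C, EtOAc) should then give 4, where the fallback rejoins the route.

## Further compounds

F1 | step 3 | 11-phenylundecanoic acid | OC(=O)CCCCCCCCCCc1ccccc1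
F2 | step 3 | 11-phenylundecanoyl chloride | O=C(Cl)CCCCCCCCCCc1ccccc1
F3 | step 2 | N-methoxy-N-methyl-11-phenylundecanamide | CON(C)C(=O)CCCCCCCCCCc1ccccc1
F4 | step 2 | 2,2-dimethyl-6-(2-oxopropyl)-4H-1,3-dioxin-4-one | CC(=O)CC1=CC(=O)OC(C)(C)O1
F5 | step 2 | 6-(2,4-dioxo-14-phenyltetradecyl)-2,2-dimethyl-4H-1,3-dioxin-4-one | CC1(C)OC(CC(=O)CC(=O)CCCCCCCCCCc2ccccc2)=CC(=O)O1
F6 | step 2 | 17-phenylheptadec-1-ene-1,3,5,7-tetrone (acylketene) | O=C=CC(=O)CC(=O)CC(=O)CCCCCCCCCCc1ccccc1
F7 | step 1 | methyl (E)-11-phenylundec-10-enoate | COC(=O)CCCCCCCC/C=C/c1ccccc1
A1 | alternative 1 | 11-phenylundecanoyl chloride | O=C(Cl)CCCCCCCCCCc1ccccc1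
A2 | alternative 1 | benzene-1,3,5-triol (phloroglucinol) | Oc1cc(O)cc(O)c1
A3 | alternative 2 | N-methoxy-N-methyl-11-phenylundecanamide | CON(C)C(=O)CCCCCCCCCCc1ccccc1
A4 | alternative 2 | 1,3,5-trimethoxybenzene | COc1cc(OC)cc(OC)c1
A5 | alternative 2 | 2,4,6-trimethoxyphenyllithium | [Li]c1c(OC)cc(OC)cc1OC
A6 | alternative 2 | 11-phenyl-1-(2,4,6-trimethoxyphenyl)undecan-1-one | COc1cc(OC)c(C(=O)CCCCCCCCCCc2ccccc2)c(OC)c1
A7 | alternative 3 | 7-oxo-7-(2,4,6-trimethoxyphenyl)heptanoic acid | COc1cc(OC)c(C(=O)CCCCCC(=O)O)c(OC)c1
A8 | alternative 3 | 6-phenylhexanoic acid | OC(=O)CCCCCc1ccccc1
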